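All runs come from a simulation for substances that don't exist; scatter was added.

A bench chemist reads the charge before the curve. Each target consumes one coupling partner and each coupling partner comes from one solid reagent, so with the solid reagent as limiting reagent the target cannot pass 60.0% of the substrate charged in north-east or north-west. This is the reagent ceiling, charged solid reagent over charged substrate. At least 40.0% of the substrate charged in either flask therefore does not become target.

| flask | substrate | solid reagent | temperature | remark | time |
|---|---|---|---|---|---|
| elm | 1 M | 0.30 M | −19 °C | run made earlier |  |
| oak | 1 M | 1.2 M | −5 °C | run made earlier |  |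
| north-east | 1.0 M | 0.600 M | −25 °C |  | 30 min |
| north-west | 1.0 M | 0.600 M | 0 °C |  | 30 min |

| run | time / min | target / % |
|---|---|---|
| elm | 1.33 | 0.1 |
| elm | 2.50 | 0.2 |
| elm | 4.00 | 0.3 |
| elm | 6.00 | 0.7 |
| elm | 10.0 | 2.7 |
| elm | 20.0 | 8.2 |
| oak | 0.500 | 0.1 |
| oak | 1.33 | 0.5 |
| oak | 2.00 | 0.9 |
| oak | 4.00 | 4.4 |
| oak | 6.00 | 11.5 |
| oak | 8.00 | 17.1 |

(standard deviation of a reading: 0.3 percentage points)

- given per volume of solution although it is solid: solid reagent
- the numbers in the tables scatter by 0.3 percentage points (one standard deviation)
- steps thought possible: substrate -> intermediate; solid reagent <-> coupling partner; intermediate -> side product; 2 coupling partner -> homo dimer; coupling partner + intermediate -> target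
- at the start none of the solid reagent is in solution

- the flask with the highest amount of target, in percent of the substrate charged ("all alike" if they lie within 1.5 percentage points) (north-east / north-west / all alike)
- final target, as a percentage of the substrate charged, in north-east
- final target, as a percentage of the substrate charged, in north-west

The rule has a border: a ceiling counts only in a flask with time to reach it, and a ratio of readings tests that. At the pace of the oak run between 4.00 min and 8.00 min, the ceiling fills in 18.9 min, which is shorter than the 30 min of north-west. At the pace of the elm run between 10.0 min and 20.0 min, it fills in 109 min, longer than the 30 min of north-east. These paces are borrowed across different solid charges, so they are rough. Still, north-west is warmer than oak, and north-east is colder than elm.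

The reckoning here therefore puts north-west just under its ceiling and north-east below the 16.5% that the elm pace gives over the whole time.

The forecast also picks north-west, with 11% for north-east and 38% for north-west: “North-west should win unless side reactions dominate strongly”. Its north-west figure lies lower than the ceiling, and there the two part.

North-east ends at 4.55% and north-west at 56.4%, so north-west leads.

    substrate → intermediate (k = 0.310 min⁻¹, Ea = 86.0 kJ mol⁻¹)
    solid reagent ⇌ coupling partner, rate k2*(cs2 - [coupling partner]) while solid is left; crystals form when [coupling partner] > cs2 (solubility = 0.220 M, k = 0.380 min⁻¹)
    intermediate → side product (k = 0.0430 min⁻¹, Ea = 80.0 kJ mol⁻¹)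
    2 coupling partner → homo dimer (k = 0.0230 M⁻¹ min⁻¹, Ea = 72.0 kJ mol⁻¹)
    coupling partner + intermediate → target (k = 0.700 M⁻¹ min⁻¹, Ea = 46.0 kJ mol⁻¹)
    (constants at 0 °C)

In north-west at 30.0 min, coupling partner goes to target 48 times as fast as to homo dimer, and the target stands at 94.0% of its ceiling, with side product at 35.6% and intermediate at 7.93%. With 1.0 M of solid reagent, a flask otherwise like north-west has its ceiling at 100%, and it ends with side product at 32.9% and target at 65.0%.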